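A decade, one power of ten, is the measure used here, and the quantity to weigh is the target share: target formed per substrate lost, the integral selectivity of a flask.

| flask | substrate | partner | capture agent | temperature | remark | time |
|---|---|---|---|---|---|---|
| alder | 20 mM | 40 mM | 0.67 mM | 80 °C | run made earlier |  |
| elm | 20 mM | 40 mM | 0.50 mM | 80 °C | run made earlier |  |
| dusk | 6.0 mM | 40.0 mM | 1.00 mM | 95 °C |  | 15 min |
| spring | 20 mM | 40.0 mM | 1.00 mM | 80 °C |  | 15 min |
| midnight | 20 mM | 12.0 mM | 1.00 mM | 40 °C |  | 15 min |
| autumn | 20 mM | 80.0 mM | 1.00 mM | 60 °C |  | 15 min |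
| summer | 10 mM | 40.0 mM | 1.00 mM | 80 °C |  | 15 min |

| run | time / min | target / % | substrate / % |
|---|---|---|---|
| alder | 0.250 | 0.2 | 82.9 |
| alder | 0.833 | 0.6 | 59.0 |
| alder | 1.33 | 1.9 | 48.5 |
| alder | 2.00 | 3.1 | 38.5 |
| alder | 3.00 | 4.4 | 28.0 |
| elm | 0.250 | 0.1 | 82.0 |
| elm | 0.833 | 0.8 | 59.7 |
| elm | 1.33 | 1.7 | 48.2 |
| elm | 2.00 | 2.9 | 37.9 |
| elm | 3.00 | 4.0 | 26.7 |

(standard deviation of a reading: 0.3 percentage points)

1. ranking by amount of target, in percent of the substrate charged, from high to low, at 15 min (dusk / spring / midnight / autumn / summer)
2. the amount of target, in percent of the substrate charged of the flask you put first, at 15 min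
3. the amount of target, in percent of the substrate charged of the flask you put last, at 15 min

- the earlier runs do not show what temperature does; that part of a forecast is a guess

Which inputs must be good? The scatter moves a share read from alder's last row by 0.0286 decade through the target reading and 0.00181 decade through the substrate reading, so neither matters. Capture agent barely shows: going from 0.50 mM to 0.67 mM moved the last target reading by 0.4 percentage points, less than the 0.42 points scatter of a difference. Temperature is a guess, but spring needs none: alder stood near half its substrate at 1.33 min, so 15 min offers 1.05 decade of spare time. Midnight does depend on it: one guessed decade of slowing at 40 °C makes 15 min worth 1.50 min at 80 °C, close to where alder held 1.9% of target. The c(partner) effect is unread, since both runs held 40 mM, yet autumn stands at 80.0 mM and midnight at 12.0 mM.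

Alder's last row gives the target share, target per substrate lost, as 6.11%. Spring should end near that figure. As a bet on first-order dependence on c(partner), with temperature left aside, autumn's share reaches 12.2%, which puts autumn first, with midnight last, under 1.9%. Summer and dusk hold spring's c(partner) with less substrate, a change neither run reads, so this reckoning sets them near spring's share and leaves their order open.

The forecast reads spring > summer > dusk > autumn > midnight, with 13% first and 1.5% last, on the ground that “Extrapolating gives spring about 13–14%”, higher than the share reckoned here.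

The flasks give autumn > summer > spring > dusk > midnight, with 28.5% first and 0.0752% last.

    substrate + partner ⇌ intermediate A (K = 9.39 M⁻¹, k = 0.192 M⁻¹ s⁻¹, Ea = 45.0 kJ mol⁻¹, ΔH = −43.0 kJ mol⁻¹)
    substrate → intermediate B (k = 0.00645 s⁻¹, Ea = 96.0 kJ mol⁻¹)
    partner + intermediate A → intermediate C (k = 0.0856 M⁻¹ s⁻¹, Ea = 63.0 kJ mol⁻¹)
    partner + intermediate B → side product A (k = 0.798 M⁻¹ s⁻¹, Ea = 42.0 kJ mol⁻¹)
    intermediate C → side product B (k = 0.00153 s⁻¹, Ea = 95.0 kJ mol⁻¹)
    intermediate C → target (k = 0.0384 s⁻¹, Ea = 94.0 kJ mol⁻¹)
    capture agent + intermediate C → trapped intermediate (k = 4.96 M⁻¹ s⁻¹, Ea = 46.0 kJ mol⁻¹)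
    (constants at 80 °C)

Spring's share comes to 7.23%, near alder's figure, while autumn's is 33.7%, 0.742 decade above alder's figure, and autumn's neighbour with 140 mM of partner holds 57.4%. In autumn at 1.15 min, substrate enters intermediate A 6.2 times as fast as intermediate B, counting the forward step alone, while intermediate A falls back 2.0 times as fast as it goes on.

The readings were computed on assumed constants; scatter was added.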